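**Plan**

1. Drimane numbering is used: ring A = C1–C5 and C10, ring B = C5–C10, C11 = the OCH2 carbon. The retrosynthesis cuts C11–O(aryl), then C8–C9, C5–C10 and C2–C3 in a single operation, leaving a C3–C8 alkynyl keto acid chloride and a C1/C2/C9–C11 iodo enoate.
2. This works because C5 is α to the C6 ketone and C10 is β to the C11 carboxyl carbon, C9 is α to C11 and C8 is β to C6 (as an ynone), and C3 is an acyl carbon on the quaternary C4. One acyl coupling (C2–C3) and two Michael closures then zip up ring A (C5–C10) and ring B (C8–C9).
3. Forward: keto acid chloride from 2,2-dimethylsuccinic anhydride (2 steps); iodo enoate from but-2-ynoic acid and (–)-8-phenylmenthol (3 steps); one-pot coupling and double cyclisation; then C3 reduction, ester/enone reduction, aryl ether formation and allylic oxidation.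
4. Stereochemistry: C10 from the 8-phenylmenthyl ester (cleaved when C11 is reduced), C5 from the chair closure (trans ring fusion), C9 from thermodynamic protonation (equatorial), C3 from equatorial hydride delivery (axial OH).

Key step: step 6

Assumption: the (E)-β,β-disubstituted 8-phenylmenthyl enoate is taken to react through its s-cis conformer, with the phenyl group covering the enoate face on the side of the auxiliary carbon that bears the dimethylbenzyl group; this leaves the Si face of C10 open, and if the sense were opposite the enantiomeric auxiliary would be used.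

**Step 1**
Reactants: 1 2,2-dimethylsuccinic anhydride; 2 prop-1-ynylmagnesium bromide
Product: 3 2,2-dimethyl-4-oxohept-5-ynoic acid
Conditions: 2 (1.05 equiv) added to 1, THF, –78 → –20 °C; 1 M HCl
Reagents that add atoms: none
Why: Acylation of a Grignard reagent by a cyclic anhydride should occur at the carbonyl remote from the gem-dimethyl group, and the magnesium carboxylate formed on ring opening should prevent a second addition; no stereocentre is formed.

**Step 2**
Reactants: 3 2,2-dimethyl-4-oxohept-5-ynoic acid
Product: 4 2,2-dimethyl-4-oxohept-5-ynoyl chloride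
Conditions: 1-chloro-N,N,2-trimethylprop-1-en-1-amine (1.1 equiv), CH2Cl2, 0 °C; concentrated and used crude at once
Reagents that add atoms: 1-chloro-N,N,2-trimethylprop-1-en-1-amine, CC(C)=C(Cl)N(C)C
Why: Acid chloride formation with an α-chloroenamine is neutral, so no HCl should add to the alkynyl ketone, and the quaternary C4 excludes ketene formation.

**Step 3**
Reactants: 5 but-2-ynoic acid; 6 (–)-8-phenylmenthol
Product: 7 8-phenylmenthyl but-2-ynoate
Conditions: DCC, DMAP (cat.), CH2Cl2, 0 → 25 °C
Reagents that add atoms: none
Why: Steglich esterification attaches the chiral alcohol that later controls C10; the stereocentres of 6 are not touched.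

**Step 4**
Reactants: 7 8-phenylmenthyl but-2-ynoate; 8 vinylmagnesium bromide
Product: 9 8-phenylmenthyl (2E)-3-methylpenta-2,4-dienoate
Conditions: 8 (1.5 equiv), CuBr·SMe2 (10 mol%), THF, –78 °C; H2O quench at –78 °C
Reagents that add atoms: none
Why: Copper-catalysed conjugate addition of a Grignard reagent to an alkynoate is a syn carbometalation, so low-temperature protonation should place the vinyl group trans to the ester and fix the alkene geometry that later decides which face of C10 is open.

**Step 5**
Reactants: 9 8-phenylmenthyl (2E)-3-methylpenta-2,4-dienoate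
Product: 11 8-phenylmenthyl (2E)-5-iodo-3-methylpent-2-enoate, via B-alkyl-9-BBN adduct 10 (not isolated)
Conditions: 9-BBN (1.1 equiv), THF, 0 → 25 °C; then NaOMe, I2, MeOH–THF, 0 °C
Reagents that add atoms: iodine, II
Why: Anti-Markovnikov hydroboration with 9-BBN should take place only at the terminal alkene, and base-induced iodinolysis of the primary B–C bond should then give the primary iodide while the trisubstituted enoate stays intact.

**Step 6**
Reactants: 11 8-phenylmenthyl (2E)-5-iodo-3-methylpent-2-enoate; 4 2,2-dimethyl-4-oxohept-5-ynoyl chloride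
Product: 15 8-phenylmenthyl 3,6-dioxodrim-7-en-11-oate, via alkylzinc iodide 12 (not isolated), via acyclic diketone 13 (not isolated), via ring A ester enolate 14 (not isolated)
Conditions: Zn dust, LiCl, THF, 40 °C; then 4 (1.1 equiv), Pd(PPh3)4 (5 mol%), THF, 0 → 25 °C; then KOt-Bu (2.5 equiv), t-BuOH, THF (high dilution), –20 → 25 °C; AcOH quench
Reagents that add atoms: none
Why: Zinc inserts into the C–I bond of 11 to give the covalent, ester-tolerant alkylzinc 12 (which should not close a three-membered ring onto its own enoate), and Negishi acylation with 4 under zerovalent palladium catalysis forms C2–C3 at the ketone level (13). KOt-Bu then removes the most acidic proton, at C5 next to the alkynyl ketone; this enolate closes ring A by 6-exo-trig Michael addition to C10 of the enoate (C5–C10), the ester enolate 14 closes ring B by 6-endo-dig Michael addition of C9 to C8 of the ynone, and proton transfer gives the stabilised C9 dienolate, which the quench converts to the conjugated enone. The closest known reaction types are the Negishi acyl coupling and the base-mediated tandem (double) intramolecular Michael annulation of a keto enoate onto an ynone. C10 is set by the 8-phenylmenthyl group, whose phenyl ring covers one face of the s-cis (E)-enoate so that C5 adds to the Si face of C10; C5 follows from a chair transition state with both carbonyl-bearing arms equatorial (C5–H trans to the C10 methyl, and still epimerisable towards the trans-fused enone); C9 is set by thermodynamic protonation that places the ester equatorial. The step needs the C5 enolate to win over enolisation at C2 (which would lead by aldol condensation of the 1,4-diketone to a cyclopentenone) and over intermolecular addition; the greater acidity of C5–H beside the alkynyl ketone, the reversibility of the aldol path, the irreversible second Michael addition and high dilution should secure this.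

**Step 7**
Reactants: 15 8-phenylmenthyl 3,6-dioxodrim-7-en-11-oate
Product: 16 8-phenylmenthyl (3S)-3-hydroxy-6-oxodrim-7-en-11-oate
Conditions: KBH(s-Bu)3 (1.5 equiv), THF, –78 °C; H2O quench
Reagents that add atoms: none
Why: Ketone reduction by a bulky trialkylborohydride should deliver hydride equatorially to the C3 ketone beside the gem-dimethyl group and give the axial (3S) alcohol, while the hindered β,β-disubstituted enone and the hindered ester are expected to survive at –78 °C.

**Step 8**
Reactants: 16 8-phenylmenthyl (3S)-3-hydroxy-6-oxodrim-7-en-11-oate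
Product: 17 (3S)-drim-7-ene-3,6,11-triol (C6 epimers)
Conditions: LiAlH4 (4 equiv), THF, 0 → 25 °C; H2O work-up
Reagents that add atoms: none
Why: Hydride reduction with LiAlH4 turns the C11 ester into the primary alcohol (releasing the auxiliary) and reduces the enone in the 1,2 sense to an allylic alcohol whose two C6 epimers both converge in step 10; once C6 is an alcohol, C9 can no longer epimerise.

**Step 9**
Reactants: 17 (3S)-drim-7-ene-3,6,11-triol; 18 umbelliferone
Product: 19 7-[(3,6-dihydroxydrim-7-en-11-yl)oxy]-2H-chromen-2-one
Conditions: 18 (1.2 equiv), PPh3, DIAD, THF, 0 → 25 °C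
Reagents that add atoms: none
Why: In the Mitsunobu etherification the acidic phenol should displace the activated primary C11 hydroxyl in preference to the hindered allylic and axial neopentyl secondary hydroxyls, and no stereocentre is involved.

**Step 10**
Reactants: 19 7-[(3,6-dihydroxydrim-7-en-11-yl)oxy]-2H-chromen-2-one
Product: 20 ferocaulidin
Conditions: MnO2 (activated, excess), CH2Cl2, 25 °C
Reagents that add atoms: none
Why: Allylic alcohol oxidation with MnO2 should be selective for the C6 allylic alcohol over the saturated C3 alcohol and restores the enone under neutral conditions, which should neither epimerise C9 nor eliminate the aryloxide.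

**Compound list**

1 | 2,2-dimethylsuccinic anhydride (3,3-dimethyloxolane-2,5-dione) | CC1(C)CC(=O)OC1=O | starting material
2 | prop-1-ynylmagnesium bromide | CC#C[Mg]Br | starting material
3 | 2,2-dimethyl-4-oxohept-5-ynoic acid | CC#CC(=O)CC(C)(C)C(=O)O | intermediate
4 | 2,2-dimethyl-4-oxohept-5-ynoyl chloride | CC#CC(=O)CC(C)(C)C(Cl)=O | intermediate
5 | but-2-ynoic acid | CC#CC(=O)O | starting material
6 | (–)-8-phenylmenthol, (1R,2S,5R)-5-methyl-2-(2-phenylpropan-2-yl)cyclohexan-1-ol | O[C@@H]1C[C@H](C)CC[C@H]1C(C)(C)c1ccccc1 | starting material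
7 | (1R,2S,5R)-8-phenylmenthyl but-2-ynoate | CC#CC(=O)O[C@@H]1C[C@H](C)CC[C@H]1C(C)(C)c1ccccc1 | intermediate
8 | vinylmagnesium bromide | C=C[Mg]Br | starting material
9 | 8-phenylmenthyl (2E)-3-methylpenta-2,4-dienoate | C=C/C(C)=C/C(=O)O[C@@H]1C[C@H](C)CC[C@H]1C(C)(C)c1ccccc1 | intermediate
10 | 8-phenylmenthyl (2E)-5-(9-borabicyclo[3.3.1]nonan-9-yl)-3-methylpent-2-enoate | C(C/C(C)=C/C(=O)O[C@@H]1C[C@H](C)CC[C@H]1C(C)(C)c1ccccc1)B1C2CCCC1CCC2 | intermediate
11 | 8-phenylmenthyl (2E)-5-iodo-3-methylpent-2-enoate | ICC/C(C)=C/C(=O)O[C@@H]1C[C@H](C)CC[C@H]1C(C)(C)c1ccccc1 | intermediate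
12 | alkylzinc iodide of 11 (C–ZnI at C2) | I[Zn]CC/C(C)=C/C(=O)O[C@@H]1C[C@H](C)CC[C@H]1C(C)(C)c1ccccc1 | intermediate
13 | 8-phenylmenthyl (2E)-3,7,7-trimethyl-6,9-dioxododec-2-en-10-ynoate | CC#CC(=O)CC(C)(C)C(=O)CC/C(C)=C/C(=O)O[C@@H]1C[C@H](C)CC[C@H]1C(C)(C)c1ccccc1 | intermediate
14 | potassium ester enolate of 8-phenylmenthyl 2-[2-(but-2-ynoyl)-1,3,3-trimethyl-4-oxocyclohexyl]acetate (C5, C10 as in 20) | CC#CC(=O)[C@@H]1C(C)(C)C(=O)CC[C@@]1(C)C=C([O-])O[C@@H]2C[C@H](C)CC[C@H]2C(C)(C)c2ccccc2.[K+] | intermediate
15 | 8-phenylmenthyl 3,6-dioxodrim-7-en-11-oate (C5, C9, C10 as in 20) | CC1=CC(=O)[C@@H]2C(C)(C)C(=O)CC[C@@]2(C)[C@@H]1C(=O)O[C@@H]1C[C@H](C)CC[C@H]1C(C)(C)c1ccccc1 | intermediate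
16 | 8-phenylmenthyl (3S)-3-hydroxy-6-oxodrim-7-en-11-oate (axial 3-OH) | CC1=CC(=O)[C@@H]2C(C)(C)[C@@H](O)CC[C@@]2(C)[C@@H]1C(=O)O[C@@H]1C[C@H](C)CC[C@H]1C(C)(C)c1ccccc1 | intermediate
17 | (3S)-drim-7-ene-3,6,11-triol, C6 epimers | CC1=CC(O)[C@@H]2C(C)(C)[C@@H](O)CC[C@@]2(C)[C@@H]1CO | intermediate
18 | umbelliferone (7-hydroxy-2H-chromen-2-one) | Oc1ccc2ccc(=O)oc2c1 | starting material
19 | 7-[(3,6-dihydroxydrim-7-en-11-yl)oxy]-2H-chromen-2-one, C6 epimers | CC1=CC(O)[C@@H]2C(C)(C)[C@@H](O)CC[C@@]2(C)[C@@H]1COc1ccc2ccc(=O)oc2c1 | intermediate
20 | ferocaulidin | CC1=CC(=O)[C@@H]2C(C)(C)[C@@H](O)CC[C@@]2(C)[C@@H]1COc1ccc2ccc(=O)oc2c1 | target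

**Step count**

Total: 10 steps. Longest linear sequence: 8 steps (steps 3–10).

**Steps most likely to fail**

Step 6. After the acyl coupling the base may enolise the new C3 ketone towards C2, so that the 1,4-diketone is lost by intramolecular aldol condensation. The alkynyl ketone may also isomerise, or the first conjugate closure onto the hindered β,β-disubstituted ester may be slow and poorly face-selective. The fallback keeps C3 at the carbinol level during the closures, so that C2 cannot enolise. It sets out from 11 (as its zinc reagent 12) and 2. Reagent 2 is added to commercial 4,4-dimethyloxolan-2-one (THF, –78 °C) to give 1-hydroxy-2,2-dimethylhept-5-yn-4-one F1, and Dess–Martin oxidation turns this into 2,2-dimethyl-4-oxohept-5-ynal F2. Zinc reagent 12 adds to the aldehyde of F2 (MgCl2, THF) to give the acyclic adduct F3 as its alkoxide, and KOt-Bu in the same flask should bring about the same two Michael closures to the bicyclic C3 alcohols F4 (both C3 epimers). Dess–Martin oxidation of F4 comes back to the route at 15.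

Step 9. Substitution at the β-branched primary carbinol beside the quaternary C10 may be slow, with competing elimination of the activated hydroxyl or reaction at the allylic hydroxyl. The fallback makes the same C–O bond from the aryl side, by palladium-catalysed C–O cross-coupling (Buchwald–Hartwig etherification) of the primary hydroxyl of 17 with commercial 7-bromo-2H-chromen-2-one (Pd2(dba)3, RockPhos, Cs2CO3, toluene, 90 °C). The primary alcohol should be arylated in preference to the two hindered secondary ones. This sets out from 17 and comes back at 19 without any new intermediate.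

Step 4. The alkene geometry may be lost by equilibration of the alkenylcopper/allenoate intermediate before protonation, which would later erode the face selection at C10. The fallback fixes the geometry in an enol triflate and couples with retention. It sets out from 6: acetoacetylation with 2,2,6-trimethyl-4H-1,3-dioxin-4-one (xylene, 130 °C) gives 8-phenylmenthyl 3-oxobutanoate F5. Enolisation with aqueous Me4NOH and trapping with Tf2O gives 8-phenylmenthyl (2E)-3-(trifluoromethylsulfonyloxy)but-2-enoate F6. Stille coupling of F6 with tributyl(vinyl)stannane (Pd(PPh3)4, LiCl, THF, 60 °C) comes back at 9.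

**Further compounds**

F1 | step 6 | 1-hydroxy-2,2-dimethylhept-5-yn-4-one | CC#CC(=O)CC(C)(C)CO
F2 | step 6 | 2,2-dimethyl-4-oxohept-5-ynal | CC#CC(=O)CC(C)(C)C=O
F3 | step 6 | 8-phenylmenthyl (2E)-6-hydroxy-3,7,7-trimethyl-9-oxododec-2-en-10-ynoate (C6 epimers) | CC#CC(=O)CC(C)(C)C(O)CC/C(C)=C/C(=O)O[C@@H]1C[C@H](C)CC[C@H]1C(C)(C)c1ccccc1
F4 | step 6 | 8-phenylmenthyl 3-hydroxy-6-oxodrim-7-en-11-oate (both C3 epimers) | CC1=CC(=O)[C@@H]2C(C)(C)C(O)CC[C@@]2(C)[C@@H]1C(=O)O[C@@H]1C[C@H](C)CC[C@H]1C(C)(C)c1ccccc1
F0 | step 9 | none | none
F5 | step 4 | 8-phenylmenthyl 3-oxobutanoate | CC(=O)CC(=O)O[C@@H]1C[C@H](C)CC[C@H]1C(C)(C)c1ccccc1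
F6 | step 4 | 8-phenylmenthyl (2E)-3-(trifluoromethylsulfonyloxy)but-2-enoate | C/C(OS(=O)(=O)C(F)(F)F)=C\C(=O)O[C@@H]1C[C@H](C)CC[C@H]1C(C)(C)c1ccccc1
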